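A small charge of capture agent, 0.0200 M set beside the reagent, stays out of this reckoning, which follows the reagent through the warmest flask, Saturday's.

| setting | ash | oak | Saturday's | Wednesday's | Monday's | Tuesday's |
|---|---|---|---|---|---|---|
| substrate | 1 M | 1 M | 1.0 M | 1.0 M | 1.0 M | 1.0 M |
| reagent | 1.5 M | 1.5 M | 1.50 M | 1.50 M | 1.50 M | 1.50 M |
| capture agent | 0.013 M | 0.030 M | 0.0200 M | 0.0200 M | 0.0200 M | 0.0200 M |
| temperature | −45 °C | −10 °C | 20 °C | −40 °C | −20 °C | 0 °C |
| remark | run made earlier | run made earlier |  |  |  |  |
| time |  |  | 5.0 min | 5.0 min | 5.0 min | 5.0 min |

- ash (time / min: double product / %, substrate / %): 8.00: 0, 99; 25.0: 0, 102; 50.0: 0, 98; 80.0: 0, 94; 90.0: 0, 94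
- oak (time / min: double product / %, substrate / %): 4.00: 3, 70; 6.00: 8, 58; 12.0: 15, 41; 20.0: 27, 34

(standard deviation of a reading: 2 percentage points)

- the flask with the highest amount of double product, in percent of the substrate charged ("all alike" if they lie within 1.5 percentage points) (Saturday's / Wednesday's / Monday's / Tuesday's / all alike)
- final double product, as a percentage of the substrate charged, in Saturday's
- final double product, as a percentage of the substrate charged, in Wednesday's
- final double product, as a percentage of the substrate charged, in Monday's
- final double product, as a percentage of the substrate charged, in Tuesday's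

Read the flask as substrate to first product to double product, with one reagent per step. Every substrate lost then takes one reagent and every double product a second, so double product equals the reagent surplus, meaning the reagent charged beyond one per substrate as a share of the substrate charged, 50.0%, plus the substrate left, minus the reagent left.

From above, a crude bound puts all reagent into double product, 75.0%. You can tighten it with the oak run, whose last reading leaves 57.0% of reagent unused, reckoned on the substrate charged. Between its last two readings substrate fell 7 percentage points while reagent use rose 19 points, and if Saturday's follows that slope, which carries the scatter, 13.0% of substrate stays, so my upper mark is 63.0%, an estimate and not a strict bound.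

From below, take no substrate left and ask how much reagent remains. Replacing reagent by its mean over the oak run to 12.0 min gives, as a reading with its scatter, a constant for the loss of substrate of 0.0658 L mol⁻¹ min⁻¹. For the step from the oak run to Saturday's I take a factor of 20.1, on the low side of the forecast's 24, use the same constant for both steps, and set the reagent's partners at a mean of 0.5 of the substrate charge. Treated on that footing as pseudo-first-order, reagent has a life of 1.51 min, shorter than 5.0 min, which on this estimate leaves 3.68% of it and gives a lower mark of 44.5%, again an estimate.

The forecast names Saturday's with 52%, inside my marks , saying “about 24× faster than −10 °C, so reagent is nearly exhausted”; for Tuesday's, Monday's and Wednesday's it gives 16%, 0.5% and 0%.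

The flasks give 56.1% in Saturday's, the most and between my marks , then 20.4%, 0.900% and 0.00639% in Tuesday's, Monday's and Wednesday's, and the scheme is this:

    substrate + reagent → first product + by-product (k = 0.0320 L mol⁻¹ s⁻¹, Ea = 70.0 kJ mol⁻¹)
    reagent + first product → double product + by-product (k = 0.0300 L mol⁻¹ s⁻¹, Ea = 64.0 kJ mol⁻¹)
    reagent + double product ⇌ triple product + by-product (K = 1.70, k = 0.0570 L mol⁻¹ s⁻¹, Ea = 45.0 kJ mol⁻¹, ΔH = 20.0 kJ mol⁻¹)
    first product + capture agent → trapped intermediate (k = 0.0160 L mol⁻¹ s⁻¹, Ea = 70.0 kJ mol⁻¹)
    (constants at 20 °C)

Saturday's ends with 13.0% of substrate, 1.8% of its reagent and 2.06% of triple product, so the surplus reckoning gives 60.2%, and the double product falls short of that by twice the triple product, 4.12%. The same flask with 1.7 M of substrate has a surplus of −11.8%, keeps 36.9% of its substrate and 0.028% of its reagent, so the reckoning gives 25.1%, and that flask holds 25.0% of double product.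

All runs are simulated for an exercise, and the scatter is random.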